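A direct plan would take the carbinol carbon C1 from (R)-4-hydroxymandelic acid A1, which after silylation, acid chloride formation and treatment with diazomethane would give the diazoketone A2; photochemical Wolff rearrangement of A2 would give the β-silyloxy aldoketene A3. The dilithium dienolate of dehydrozingerone A4 would attack A3 to form C3–C4, and fluoride would free the hydroxyls. Its weakest steps would be:
- the C-acylation of a ketone enolate by a ketene, which would be unprecedented as a 1,3-diketone synthesis and open to O-acylation, ketene dimerisation and loss of silanolate;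
- the diazomethane homologation, which would be hazardous and would pass an acid chloride that could lose its configuration by way of a ketene;
- the coupling of a flow photolysis to a cryogenic enolate, which would depend on exact timing and dryness.

**New strategy.** The enolised 3,5-dione (O–C3–C4–C5–O) is read as a ring-opened isoxazole. The chain would therefore be joined at C4–C5 by a [3+2] cycloaddition of the nitrile oxide of coniferaldehyde (C5–C7) with the terminal alkyne of an (S)-homopropargylic silyl ether (C1–C4), whose stereocentre would come from a catalytic asymmetric propargylation of 4-silyloxybenzaldehyde. One operation would form C4–C5, place oxygen on C3 and nitrogen on C5, and lock the dione as a non-enolisable heteroaromatic; N–O cleavage and hydrolysis would release it late. No enolate acylation, ketene, diazomethane or photolysis is needed, and no carbanion ever sits beside the C1 leaving group.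

Key step: step 5

Assumption: the C4=C5 enol double bond is a tautomeric element of the 3,5-dione without fixed configuration, so the target is written with the enol geometry of its given string; the fixed elements are C1 (S) and C6=C7 (E).

Atoms are numbered as in the heptane chain of the target (C1 = carbinol carbon, C7 = carbon on the guaiacyl ring). TBS = tert-butyldimethylsilyl.

**Step 1**
Reactants: 1 4-(TBS-oxy)benzaldehyde; 2 allenylboronic acid pinacol ester
Product: 4 (1S)-1-[4-(TBS-oxy)phenyl]but-3-yn-1-ol, via borate ester 3 (not isolated)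
Conditions: 2 (1.5 equiv), (S)-TRIP [(S)-3,3′-bis(2,4,6-triisopropylphenyl)-1,1′-binaphthyl-2,2′-diyl hydrogen phosphate] (5 mol %), 4 Å MS, toluene, −20 °C; sat. aq. NaHCO3, rt
Reagents that add atoms: none
Why: Brønsted-acid-catalysed asymmetric propargylation (allenylboration through a closed six-membered chair transition state in which the phosphoric acid binds a boronate oxygen and the formyl hydrogen): the γ-carbon of 2 should add to the Si face of 1 under the S acid, by the model in which the R acid directs Re-face attack, which sets C1 as S, and the bicarbonate work-up hydrolyses borate 3.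

**Step 2**
Reactants: 4 (1S)-1-[4-(TBS-oxy)phenyl]but-3-yn-1-ol
Product: 5 (1S)-1-(TBS-oxy)-1-[4-(TBS-oxy)phenyl]but-3-yne
Conditions: TBSCl (1.3 equiv), imidazole (2.5 equiv), DMF, rt
Reagents that add atoms: tert-butyldimethylsilyl chloride, CC(C)(C)[Si](C)(C)Cl
Why: Imidazole-promoted O-silylation breaks no bond at C1 (it stays S) and caps the carbinol so that it can later neither close onto C5 to a dihydropyranone nor leave by elimination.

**Step 3**
Reactants: 6 coniferaldehyde, (2E)-3-(4-hydroxy-3-methoxyphenyl)prop-2-enal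
Product: 7 (2E)-3-[4-(TBS-oxy)-3-methoxyphenyl]prop-2-enal
Conditions: TBSCl (1.2 equiv), imidazole (2.2 equiv), DMF, 0 °C → rt
Reagents that add atoms: tert-butyldimethylsilyl chloride, CC(C)(C)[Si](C)(C)Cl
Why: O-silylation of the phenol, so that neither the chlorinating agent nor the nitrile oxide of the key step meets a free phenol; the E alkene is not involved.

**Step 4**
Reactants: 7 (2E)-3-[4-(TBS-oxy)-3-methoxyphenyl]prop-2-enal
Product: 8 (1E,2E)-3-[4-(TBS-oxy)-3-methoxyphenyl]prop-2-enal oxime
Conditions: NH2OH·HCl (1.2 equiv), NaOAc (1.5 equiv), EtOH, rt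
Reagents that add atoms: hydroxylamine hydrochloride, NO.Cl
Why: Oxime condensation at the aldehyde; the geometry of the new C=N bond is irrelevant because both isomers lead to the same nitrile oxide.

**Step 5**
Reactants: 8 (1E,2E)-3-[4-(TBS-oxy)-3-methoxyphenyl]prop-2-enal oxime; 5 (1S)-1-(TBS-oxy)-1-[4-(TBS-oxy)phenyl]but-3-yne
Product: 11 3-{(E)-2-[4-(TBS-oxy)-3-methoxyphenyl]ethenyl}-5-{(2S)-2-(TBS-oxy)-2-[4-(TBS-oxy)phenyl]ethyl}isoxazole, via hydroximoyl chloride 9 (not isolated), via nitrile oxide 10 (not isolated)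
Conditions: 8 (1.5 equiv), NCS (1.55 equiv), DMF, rt, 2 h; then 5 (1.0 equiv), CH2Cl2, Et3N (1.7 equiv, syringe pump, 8 h), rt
Reagents that add atoms: N-chlorosuccinimide, O=C1CCC(=O)N1Cl (chlorine of 9 only, no atom of it stays in 11)
Why: NCS chlorinates the aldoxime carbon to hydroximoyl chloride 9, Et3N removes HCl to give the conjugated nitrile oxide 10, and this 1,3-dipole adds to the terminal alkyne of 5 in a concerted, asynchronous [3+2] cycloaddition that forms C4–C5 and O–C3 together, the closest known reaction type being the Huisgen nitrile oxide–alkyne cycloaddition to 3,5-disubstituted isoxazoles. The isoxazole ring is closed by this intermolecular suprafacial cycloaddition, not by cyclisation of a chain, and is aromatic as formed, without an oxidation. No stereocentre is formed: C1 is two bonds from the reacting alkyne, has no acidic hydrogen because no carbonyl group is present yet, and stays S. The step needs regioselectivity for the 3,5- over the 3,4-isomer, which the monosubstituted alkyne secures because the dipole carbon bonds to the unhindered terminal carbon with the larger HOMO coefficient while oxygen goes to the substituted carbon C3. It also needs chemoselectivity against dimerisation to the furoxan and against addition to the styryl double bond, secured by slow addition of the base, the excess of 8, and the higher dipolarophilicity of a terminal alkyne over a conjugated trans-disubstituted alkene. The product holds the whole C1–C7 chain with both heteroatom positions of the dione fixed in a non-enolisable heteroaromatic, so the β-silyloxy group cannot be eliminated.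

**Step 6**
Reactants: 11 3-styryl-5-[(2S)-2-silyloxy-2-arylethyl]isoxazole
Product: 13 (1S,6E)-1-(TBS-oxy)-1-[4-(TBS-oxy)phenyl]-7-[4-(TBS-oxy)-3-methoxyphenyl]-5-hydroxyhepta-4,6-dien-3-one (enol form of the 3,5-dione), via enaminone 12 (not isolated)
Conditions: Mo(CO)6 (1.0 equiv), MeCN/H2O (10:1), 80 °C; filter (Celite), concentrate; 5% aq. oxalic acid/THF (1:3), rt
Reagents that add atoms: water, O
Why: Reductive N–O cleavage of the isoxazole by zerovalent molybdenum (Mo(CO)6/water) should give the Z vinylogous amide 12 without touching the styryl alkene or the silyl ethers, and mild aqueous acid hydrolysis of this primary enaminone (C4 protonation, addition of water to the C5 iminium, loss of ammonia) should release the enolised dione, while the C1 silyl ether prevents cyclisation and elimination and C1 stays S.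

**Step 7**
Reactants: 13 tris-TBS ether of the target
Product: 14 target, (1S,6E)-1,5-dihydroxy-7-(4-hydroxy-3-methoxyphenyl)-1-(4-hydroxyphenyl)hepta-4,6-dien-3-one
Conditions: HF·pyridine (excess), pyridine, THF, 0 °C → rt; pH 7 phosphate buffer
Reagents that add atoms: none
Why: Fluoride-driven cleavage of the three silyl ethers (silyl ether deprotection) in a pyridine-buffered medium should avoid both enolate chemistry (retro-aldol, elimination) and strong acid (dihydropyranone closure, benzylic ionisation), so no bond at C1 is broken and it stays S.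

## Compound list

1 | 4-(tert-butyldimethylsilyloxy)benzaldehyde | CC(C)(C)[Si](C)(C)Oc1ccc(C=O)cc1 | starting material
2 | allenylboronic acid pinacol ester, 4,4,5,5-tetramethyl-2-(propa-1,2-dien-1-yl)-1,3,2-dioxaborolane | C=C=CB1OC(C)(C)C(C)(C)O1 | starting material
3 | 2-{[(1S)-1-(4-TBS-oxyphenyl)but-3-yn-1-yl]oxy}-4,4,5,5-tetramethyl-1,3,2-dioxaborolane | C#CC[C@H](OB1OC(C)(C)C(C)(C)O1)c1ccc(O[Si](C)(C)C(C)(C)C)cc1 | intermediate (not isolated)
4 | (1S)-1-[4-(TBS-oxy)phenyl]but-3-yn-1-ol | C#CC[C@H](O)c1ccc(O[Si](C)(C)C(C)(C)C)cc1 | intermediate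
5 | (1S)-1-(TBS-oxy)-1-[4-(TBS-oxy)phenyl]but-3-yne | C#CC[C@H](O[Si](C)(C)C(C)(C)C)c1ccc(O[Si](C)(C)C(C)(C)C)cc1 | intermediate
6 | coniferaldehyde, (2E)-3-(4-hydroxy-3-methoxyphenyl)prop-2-enal | COc1cc(/C=C/C=O)ccc1O | starting material
7 | (2E)-3-[4-(TBS-oxy)-3-methoxyphenyl]prop-2-enal | COc1cc(/C=C/C=O)ccc1O[Si](C)(C)C(C)(C)C | intermediate
8 | (1E,2E)-3-[4-(TBS-oxy)-3-methoxyphenyl]prop-2-enal oxime | COc1cc(/C=C/C=N/O)ccc1O[Si](C)(C)C(C)(C)C | intermediate
9 | (1Z,2E)-N-hydroxy-3-[4-(TBS-oxy)-3-methoxyphenyl]prop-2-enimidoyl chloride | COc1cc(/C=C/C(Cl)=N/O)ccc1O[Si](C)(C)C(C)(C)C | intermediate (not isolated)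
10 | (2E)-3-[4-(TBS-oxy)-3-methoxyphenyl]prop-2-enenitrile oxide | COc1cc(/C=C/C#[N+][O-])ccc1O[Si](C)(C)C(C)(C)C | intermediate (not isolated)
11 | 3-{(E)-2-[4-(TBS-oxy)-3-methoxyphenyl]ethenyl}-5-{(2S)-2-(TBS-oxy)-2-[4-(TBS-oxy)phenyl]ethyl}isoxazole | COc1cc(/C=C/c2cc(C[C@H](O[Si](C)(C)C(C)(C)C)c3ccc(O[Si](C)(C)C(C)(C)C)cc3)on2)ccc1O[Si](C)(C)C(C)(C)C | intermediate
12 | (1S,4Z,6E)-5-amino-1-(TBS-oxy)-1-[4-(TBS-oxy)phenyl]-7-[4-(TBS-oxy)-3-methoxyphenyl]hepta-4,6-dien-3-one | COc1cc(/C=C/C(N)=C/C(=O)C[C@H](O[Si](C)(C)C(C)(C)C)c2ccc(O[Si](C)(C)C(C)(C)C)cc2)ccc1O[Si](C)(C)C(C)(C)C | intermediate (not isolated)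
13 | (1S,6E)-1-(TBS-oxy)-1-[4-(TBS-oxy)phenyl]-7-[4-(TBS-oxy)-3-methoxyphenyl]-5-hydroxyhepta-4,6-dien-3-one | COc1cc(/C=C/C(O)=C\C(=O)C[C@H](O[Si](C)(C)C(C)(C)C)c2ccc(O[Si](C)(C)C(C)(C)C)cc2)ccc1O[Si](C)(C)C(C)(C)C | intermediate
14 | (1S,6E)-1,5-dihydroxy-7-(4-hydroxy-3-methoxyphenyl)-1-(4-hydroxyphenyl)hepta-4,6-dien-3-one | COc1cc(/C=C/C(O)=C\C(=O)C[C@H](O)c2ccc(O)cc2)ccc1O | target

**Total step count:** 7. **Longest linear sequence:** 5 (steps 1, 2, 5, 6, 7; the branch of steps 3 and 4 joins at step 5).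

**Steps most likely to fail**

Step 5. The nitrile oxide may dimerise or add to a styryl double bond faster than it finds the alkyne, or the chlorinating agent may attack the electron-rich arene. The fallback sets out from 5 and 7 and replaces the cycloaddition by acetylide addition and formal hydration of an ynone. Alkyne 5 would be lithiated (n-BuLi, THF, −78 °C) and added to aldehyde 7 to give (1E,7S)-7-(TBS-oxy)-1-[4-(TBS-oxy)-3-methoxyphenyl]-7-[4-(TBS-oxy)phenyl]hept-1-en-4-yn-3-ol F1 as a mixture of carbinol epimers. Oxidation with MnO2 in CH2Cl2 would give the cross-conjugated ynone, (1E,7S)-7-(TBS-oxy)-1-[4-(TBS-oxy)-3-methoxyphenyl]-7-[4-(TBS-oxy)phenyl]hept-1-en-4-yn-3-one F2. Conjugate addition of diethylamine (EtOH, rt) to the alkyne carbon remote from the carbonyl group, which is C3 of the target chain, would give the vinylogous amide, (1E,4E,7S)-5-(diethylamino)-7-(TBS-oxy)-1-[4-(TBS-oxy)-3-methoxyphenyl]-7-[4-(TBS-oxy)phenyl]hepta-1,4-dien-3-one F3. Hydrolysis with aqueous oxalic acid in THF would bring the sequence back to the route at 13.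

Step 6. Hydrolysis of the vinylogous amide may stall, or the acid may remove the benzylic silyl group and allow ring closure to a dihydropyranone or dehydration. The fallback sets out from 4 and 7 and gives up the heterocycle for an intramolecular O-to-C acyl transfer. Aldehyde 7 would be oxidised (NaClO2, NaH2PO4, 2-methylbut-2-ene, t-BuOH/H2O) to (2E)-3-[4-(TBS-oxy)-3-methoxyphenyl]prop-2-enoic acid F4. Esterification of 4 by this acid (DCC, DMAP, CH2Cl2) would give (1S)-1-[4-(TBS-oxy)phenyl]but-3-yn-1-yl (2E)-3-[4-(TBS-oxy)-3-methoxyphenyl]prop-2-enoate F5. Hydration of the terminal alkyne (Ph3PAuNTf2, monovalent gold, catalytic, dioxane/H2O, rt), assisted by the neighbouring ester carbonyl, would give the methyl ketone, (1S)-3-oxo-1-[4-(TBS-oxy)phenyl]butyl (2E)-3-[4-(TBS-oxy)-3-methoxyphenyl]prop-2-enoate F6. LiN(SiMe3)2 (3 equiv, THF, −78 °C, then AcOH) would form the kinetic methyl enolate, which would take the acyl group from oxygen through a six-membered tetrahedral intermediate and give (1S,6E)-1,5-dihydroxy-1-[4-(TBS-oxy)phenyl]-7-[4-(TBS-oxy)-3-methoxyphenyl]hepta-4,6-dien-3-one F7. HF·pyridine in pyridine/THF would then give 14, where the sequence comes back to the route.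

Step 1. Facial selectivity may be insufficient with this electron-rich aldehyde, or the sense of induction may be opposite to the model. The fallback sets out from 1 and separates the enantiomers instead of forming one. Zinc powder and propargyl bromide (THF/sat. aq. NH4Cl, 0 °C) would give racemic 1-[4-(TBS-oxy)phenyl]but-3-yn-1-ol F8. Kinetic resolution with Candida antarctica lipase B and vinyl acetate (toluene, rt) should, by the usual empirical rule for secondary carbinols, acylate the R enantiomer to (1R)-1-[4-(TBS-oxy)phenyl]but-3-yn-1-yl acetate F9 and leave the S alcohol. After chromatographic removal of F9 the sequence comes back to the route at 4.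

## Further compounds

F1 | step 5 | (1E,7S)-7-(TBS-oxy)-1-[4-(TBS-oxy)-3-methoxyphenyl]-7-[4-(TBS-oxy)phenyl]hept-1-en-4-yn-3-ol (both C3 epimers) | COc1cc(/C=C/C(O)C#CC[C@H](O[Si](C)(C)C(C)(C)C)c2ccc(O[Si](C)(C)C(C)(C)C)cc2)ccc1O[Si](C)(C)C(C)(C)C
F2 | step 5 | (1E,7S)-7-(TBS-oxy)-1-[4-(TBS-oxy)-3-methoxyphenyl]-7-[4-(TBS-oxy)phenyl]hept-1-en-4-yn-3-one | COc1cc(/C=C/C(=O)C#CC[C@H](O[Si](C)(C)C(C)(C)C)c2ccc(O[Si](C)(C)C(C)(C)C)cc2)ccc1O[Si](C)(C)C(C)(C)C
F3 | step 5 | (1E,4E,7S)-5-(diethylamino)-7-(TBS-oxy)-1-[4-(TBS-oxy)-3-methoxyphenyl]-7-[4-(TBS-oxy)phenyl]hepta-1,4-dien-3-one | COc1cc(/C=C/C(=O)/C=C(\C[C@H](O[Si](C)(C)C(C)(C)C)c2ccc(O[Si](C)(C)C(C)(C)C)cc2)N(CC)CC)ccc1O[Si](C)(C)C(C)(C)C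
F4 | step 6 | (2E)-3-[4-(TBS-oxy)-3-methoxyphenyl]prop-2-enoic acid | COc1cc(/C=C/C(=O)O)ccc1O[Si](C)(C)C(C)(C)C
F5 | step 6 | (1S)-1-[4-(TBS-oxy)phenyl]but-3-yn-1-yl (2E)-3-[4-(TBS-oxy)-3-methoxyphenyl]prop-2-enoate | COc1cc(/C=C/C(=O)O[C@@H](CC#C)c2ccc(O[Si](C)(C)C(C)(C)C)cc2)ccc1O[Si](C)(C)C(C)(C)C
F6 | step 6 | (1S)-3-oxo-1-[4-(TBS-oxy)phenyl]butyl (2E)-3-[4-(TBS-oxy)-3-methoxyphenyl]prop-2-enoate | COc1cc(/C=C/C(=O)O[C@@H](CC(C)=O)c2ccc(O[Si](C)(C)C(C)(C)C)cc2)ccc1O[Si](C)(C)C(C)(C)C
F7 | step 6 | (1S,6E)-1,5-dihydroxy-1-[4-(TBS-oxy)phenyl]-7-[4-(TBS-oxy)-3-methoxyphenyl]hepta-4,6-dien-3-one | COc1cc(/C=C/C(O)=C\C(=O)C[C@H](O)c2ccc(O[Si](C)(C)C(C)(C)C)cc2)ccc1O[Si](C)(C)C(C)(C)C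
F8 | step 1 | racemic 1-[4-(TBS-oxy)phenyl]but-3-yn-1-ol | C#CCC(O)c1ccc(O[Si](C)(C)C(C)(C)C)cc1
F9 | step 1 | (1R)-1-[4-(TBS-oxy)phenyl]but-3-yn-1-yl acetate | C#CC[C@@H](OC(C)=O)c1ccc(O[Si](C)(C)C(C)(C)C)cc1
A1 | direct plan | (R)-4-hydroxymandelic acid | O[C@@H](C(=O)O)c1ccc(O)cc1
A2 | direct plan | (1R)-1-(TBS-oxy)-1-[4-(TBS-oxy)phenyl]-3-diazopropan-2-one | CC(C)(C)[Si](C)(C)O[C@@H](C(=O)C=[N+]=[N-])c1ccc(O[Si](C)(C)C(C)(C)C)cc1
A3 | direct plan | (3S)-3-(TBS-oxy)-3-[4-(TBS-oxy)phenyl]prop-1-en-1-one (aldoketene) | CC(C)(C)[Si](C)(C)O[C@@H](C=C=O)c1ccc(O[Si](C)(C)C(C)(C)C)cc1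
A4 | direct plan | dehydrozingerone, (3E)-4-(4-hydroxy-3-methoxyphenyl)but-3-en-2-one | COc1cc(/C=C/C(C)=O)ccc1O
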